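**Strategy.** Everything rests on disconnecting the O3'–C11 bond of the 1,4-dioxane ring D. C11 is benzylic to the para-oxygenated guaiacyl ring E, so a C11 carbinol ionises in acid and the adjacent 3'-phenol on ring B captures the cation. Because this closure is reversible, the C11 aryl group settles trans to the C10 substituent, both equatorial on ring D. One operation therefore makes ring D, the O3'–C11 bond and the C11 stereocentre from either carbinol epimer. The precursor is a methyl 3-hydroxy-4-aryloxybenzoate in which O4' is already bonded to C10, the (S) centre having been set by Mitsunobu inversion of a glycerol-derived alcohol; O3' stays masked as an allyl ether until just before cyclisation.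

Key step: step 9

Remarks on the chemistry:
- Labels follow silybin numbering: C10 carries the CH2OH group and is bonded to O4'; C11 carries ring E and is bonded to O3'; rings A and C are the chromenone, ring B the catechol-derived ring.
- In benzodioxine locants the aryl-bearing carbon is C3, its oxygen lying meta to the ester carbon, so the cyclised ester is a 3-aryl-2-(benzyloxymethyl)-6-carboxylate.
- The change from (S) in 3 to (R) in 4 is a change of CIP priorities only; the centre itself is inverted once, in step 3.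
- C11 of 11 and 12 is an epimer mixture and is left undefined in their SMILES.

**Step 1**
Reactants: 1 methyl 3,4-dihydroxybenzoate
Product: 2 methyl 4-hydroxy-3-(prop-2-en-1-yloxy)benzoate
Conditions: NaH (2.1 equiv), DMSO, 20 °C; then allyl bromide (1.0 equiv), 20 °C
Reagents that add atoms: allyl bromide, C=CCBr
Why: In the catecholate dianion the 3-oxide is not delocalised into the para ester and is the more nucleophilic oxygen, so one equivalent of halide should give the 3-O-allyl ether and leave the more acidic 4-OH free for step 3 (regioselective Williamson mono-alkylation of a catechol dianion).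

**Step 2**
Reactants: 3 (S)-3-(benzyloxy)propane-1,2-diol
Product: 4 (R)-1-(benzyloxy)-3-[(tert-butyldimethylsilyl)oxy]propan-2-ol
Conditions: TBSCl (1.05 equiv), imidazole, CH2Cl2, 0 °C
Reagents that add atoms: tert-butyldimethylsilyl chloride, CC(C)(C)[Si](C)(C)Cl
Why: Silyl ether formation with the bulky chlorosilane should take the primary hydroxyl selectively on steric grounds and does not touch the stereocentre.

**Step 3**
Reactants: 2 methyl 4-hydroxy-3-(prop-2-en-1-yloxy)benzoate; 4 (R)-1-(benzyloxy)-3-[(tert-butyldimethylsilyl)oxy]propan-2-ol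
Product: 5 methyl 4-{[(2S)-1-(benzyloxy)-3-[(tert-butyldimethylsilyl)oxy]propan-2-yl]oxy}-3-(prop-2-en-1-yloxy)benzoate
Conditions: PPh3, DIAD, THF, 0 → 20 °C
Reagents that add atoms: none
Why: Mitsunobu etherification, in which the acidic 4-phenol displaces the phosphonium-activated secondary alcohol by SN2, so the carbinol centre is inverted and becomes C10 with the (S) configuration of the target while the O4'–C10 regiochemistry is fixed unambiguously.

**Step 4**
Reactants: 5 methyl 4-{[(2S)-1-(benzyloxy)-3-[(tert-butyldimethylsilyl)oxy]propan-2-yl]oxy}-3-(prop-2-en-1-yloxy)benzoate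
Product: 6 methyl 4-{[(2R)-1-(benzyloxy)-3-hydroxypropan-2-yl]oxy}-3-(prop-2-en-1-yloxy)benzoate
Conditions: TsOH·H2O (0.1 equiv), MeOH, 20 °C
Reagents that add atoms: none
Why: Acid-catalysed methanolysis should cleave the primary silyl ether quickly while the allyl and benzyl ethers and the methyl ester are inert (silyl ether solvolysis).

**Step 5**
Reactants: 6 methyl 4-{[(2R)-1-(benzyloxy)-3-hydroxypropan-2-yl]oxy}-3-(prop-2-en-1-yloxy)benzoate
Product: 7 methyl 4-{[(2S)-1-(benzyloxy)-3-oxopropan-2-yl]oxy}-3-(prop-2-en-1-yloxy)benzoate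
Conditions: Dess–Martin periodinane (1.2 equiv), CH2Cl2, 0 → 20 °C; crude aldehyde used at once
Reagents that add atoms: none
Why: Dess–Martin oxidation is non-basic, so the configurationally sensitive alpha-aryloxy aldehyde should form without enolisation at C10.

**Step 6**
Reactants: 8 4-bromo-2-methoxyphenol
Product: 9 1-(benzyloxy)-4-bromo-2-methoxybenzene
Conditions: BnBr, K2CO3, DMF, 20 °C
Reagents that add atoms: benzyl bromide, BrCc1ccccc1
Why: Williamson benzylation of the phenol is straightforward and the aryl bromide does not react.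

**Step 7**
Reactants: 7 methyl 4-{[(2S)-1-(benzyloxy)-3-oxopropan-2-yl]oxy}-3-(prop-2-en-1-yloxy)benzoate; 9 1-(benzyloxy)-4-bromo-2-methoxybenzene
Product: 11 methyl 4-{[(2S)-1-(benzyloxy)-3-[4-(benzyloxy)-3-methoxyphenyl]-3-hydroxypropan-2-yl]oxy}-3-(prop-2-en-1-yloxy)benzoate (both C3 epimers), via arylmagnesium bromide 10 (not isolated)
Conditions: Mg turnings, THF, 40 °C (9 → 10); then 7, THF, −78 °C
Reagents that add atoms: none
Why: Grignard 1,2-addition, in which the aldehyde reacts far faster at −78 °C than the electron-rich methyl benzoate and faster than it is deprotonated, so C10 is kept and C11 forms as an epimer mixture that is harmless because step 9 passes through a planar cation.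

**Step 8**
Reactants: 11 methyl 4-{[(2S)-1-(benzyloxy)-3-[4-(benzyloxy)-3-methoxyphenyl]-3-hydroxypropan-2-yl]oxy}-3-(prop-2-en-1-yloxy)benzoate (both C3 epimers)
Product: 12 methyl 4-{[(2S)-1-(benzyloxy)-3-[4-(benzyloxy)-3-methoxyphenyl]-3-hydroxypropan-2-yl]oxy}-3-hydroxybenzoate (both C3 epimers)
Conditions: Pd(PPh3)4 (5 mol%), morpholine (3 equiv), THF, 20 °C
Reagents that add atoms: none
Why: Tsuji–Trost deallylation, in which zerovalent palladium ionises the aryl allyl ether to a pi-allyl complex that morpholine captures, freeing the 3'-phenol under neutral conditions that leave the benzylic carbinol, the benzyl ethers and the ester untouched.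

**Step 9**
Reactants: 12 methyl 4-{[(2S)-1-(benzyloxy)-3-[4-(benzyloxy)-3-methoxyphenyl]-3-hydroxypropan-2-yl]oxy}-3-hydroxybenzoate (both C3 epimers)
Product: 13 methyl (2S,3S)-3-[4-(benzyloxy)-3-methoxyphenyl]-2-[(benzyloxy)methyl]-2,3-dihydro-1,4-benzodioxine-6-carboxylate
Conditions: CF3CO2H (10 equiv), CH2Cl2 (0.01 M), 0 → 20 °C
Reagents that add atoms: none
Why: The acid protonates the C11 hydroxyl of either epimer and water leaves, giving one planar benzylic cation delocalised into ring E and onto its para benzyloxy oxygen, in effect an O-benzylated quinone methide; the closest known reaction type is the acid-mediated quinone-methide (benzylic cation) oxa-cyclisation used to make trans-2-aryl-1,4-benzodioxanes. The free 3'-OH of ring B adds to C11 in a 6-exo-trig closure that forms the O3'–C11 bond and ring D. The new C11 stereocentre is set under thermodynamic control by the existing C10 centre: the closure is reversible in the acid, so the ring settles with the C11 aryl and the C10 benzyloxymethyl groups trans and both pseudo-equatorial. C10 carries no ionisable group and stays sp3, so the (S) configuration from step 3 is kept and the product is (2S,3S). The step needs ionisation at C11 only and O-capture rather than C-capture of the cation; the first is secured because C11 is the only carbinol and the only centre with para-alkoxyaryl stabilisation, the second by the six-membered geometry, the electron-poor benzoate ring B and high dilution. Regiochemistry is not at stake because O4' was already tied to C10 in step 3.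

**Step 10**
Reactants: 13 methyl (2S,3S)-3-[4-(benzyloxy)-3-methoxyphenyl]-2-[(benzyloxy)methyl]-2,3-dihydro-1,4-benzodioxine-6-carboxylate
Product: 14 [(2S,3S)-3-[4-(benzyloxy)-3-methoxyphenyl]-2-[(benzyloxy)methyl]-2,3-dihydro-1,4-benzodioxin-6-yl]methanol
Conditions: LiAlH4, THF, 0 °C
Reagents that add atoms: none
Why: Hydride reduction of the aryl ester to the benzylic alcohol is reliable, and the ethers and both stereocentres are inert to LiAlH4.

**Step 11**
Reactants: 14 [(2S,3S)-3-[4-(benzyloxy)-3-methoxyphenyl]-2-[(benzyloxy)methyl]-2,3-dihydro-1,4-benzodioxin-6-yl]methanol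
Product: 15 (2S,3S)-3-[4-(benzyloxy)-3-methoxyphenyl]-2-[(benzyloxy)methyl]-2,3-dihydro-1,4-benzodioxine-6-carbaldehyde
Conditions: activated MnO2, CH2Cl2, 20 °C
Reagents that add atoms: none
Why: MnO2 oxidises primary benzylic alcohols selectively to aldehydes without over-oxidation and without acid or base that could disturb ring D.

**Step 12**
Reactants: 16 1-(2,4,6-trihydroxyphenyl)ethan-1-one
Product: 17 1-[2,4-bis(benzyloxy)-6-hydroxyphenyl]ethan-1-one
Conditions: BnBr (2.1 equiv), K2CO3, acetone, reflux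
Reagents that add atoms: benzyl bromide, BrCc1ccccc1
Why: Williamson benzylation takes the 4-OH and one ortho OH, while the remaining ortho hydroxyl is held in a hydrogen bond to the ketone and should stay free.

**Step 13**
Reactants: 15 (2S,3S)-3-[4-(benzyloxy)-3-methoxyphenyl]-2-[(benzyloxy)methyl]-2,3-dihydro-1,4-benzodioxine-6-carbaldehyde; 17 1-[2,4-bis(benzyloxy)-6-hydroxyphenyl]ethan-1-one
Product: 18 (2E)-1-[2,4-bis(benzyloxy)-6-hydroxyphenyl]-3-[(2S,3S)-3-[4-(benzyloxy)-3-methoxyphenyl]-2-[(benzyloxy)methyl]-2,3-dihydro-1,4-benzodioxin-6-yl]prop-2-en-1-one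
Conditions: KOH (50% aq.), EtOH/THF, 20 °C
Reagents that add atoms: none
Why: Claisen–Schmidt condensation, in which the enolate of the methyl ketone adds to the non-enolisable aldehyde and the adduct loses water to the conjugated E-enone, with no base-labile site in the benzodioxane.

**Step 14**
Reactants: 18 (2E)-1-[2,4-bis(benzyloxy)-6-hydroxyphenyl]-3-[(2S,3S)-3-[4-(benzyloxy)-3-methoxyphenyl]-2-[(benzyloxy)methyl]-2,3-dihydro-1,4-benzodioxin-6-yl]prop-2-en-1-one
Product: 20 5,7-bis(benzyloxy)-2-[(2S,3S)-3-[4-(benzyloxy)-3-methoxyphenyl]-2-[(benzyloxy)methyl]-2,3-dihydro-1,4-benzodioxin-6-yl]-3-hydroxy-4H-chromen-4-one, via trans-3-hydroxyflavanone 19 (not isolated)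
Conditions: H2O2 (30% aq.), NaOH (aq.), MeOH/THF, 0 → 20 °C
Reagents that add atoms: hydrogen peroxide, OO
Why: Algar–Flynn–Oyamada reaction, in which alkaline peroxide closes the 2'-phenoxide onto the beta-carbon with hydroxylation at the alpha-carbon to give 19, which is dehydrogenated in the same medium to the flavonol, the para oxygen O4' of ring B favouring beta-attack over aurone formation.

**Step 15**
Reactants: 20 5,7-bis(benzyloxy)-2-[(2S,3S)-3-[4-(benzyloxy)-3-methoxyphenyl]-2-[(benzyloxy)methyl]-2,3-dihydro-1,4-benzodioxin-6-yl]-3-hydroxy-4H-chromen-4-one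
Product: 21 2,3-dehydrosilybin B, 2-[(2S,3S)-3-(4-hydroxy-3-methoxyphenyl)-2-(hydroxymethyl)-2,3-dihydro-1,4-benzodioxin-6-yl]-3,5,7-trihydroxy-4H-chromen-4-one
Conditions: H2 (1 atm), Pd/C (10 wt%), THF/MeOH, 20 °C
Reagents that add atoms: none
Why: Catalytic hydrogenolysis removes the four O-benzyl groups, while the cyclic benzylic ether at C11 and the chromenone double bond react far more slowly under these mild conditions, so stopping at full debenzylation should leave both stereocentres intact.

**Compound list**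

1 | methyl 3,4-dihydroxybenzoate | COC(=O)c1ccc(O)c(O)c1 | starting material
2 | methyl 4-hydroxy-3-(prop-2-en-1-yloxy)benzoate | COC(=O)c1ccc(O)c(OCC=C)c1 | intermediate
3 | (S)-3-(benzyloxy)propane-1,2-diol | OC[C@H](O)COCc1ccccc1 | starting material
4 | (R)-1-(benzyloxy)-3-[(tert-butyldimethylsilyl)oxy]propan-2-ol | CC(C)(C)[Si](C)(C)OC[C@H](O)COCc1ccccc1 | intermediate
5 | methyl 4-{[(2S)-1-(benzyloxy)-3-[(tert-butyldimethylsilyl)oxy]propan-2-yl]oxy}-3-(prop-2-en-1-yloxy)benzoate | COC(=O)c1ccc(O[C@H](CO[Si](C)(C)C(C)(C)C)COCc2ccccc2)c(OCC=C)c1 | intermediate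
6 | methyl 4-{[(2R)-1-(benzyloxy)-3-hydroxypropan-2-yl]oxy}-3-(prop-2-en-1-yloxy)benzoate | COC(=O)c1ccc(O[C@H](CO)COCc2ccccc2)c(OCC=C)c1 | intermediate
7 | methyl 4-{[(2S)-1-(benzyloxy)-3-oxopropan-2-yl]oxy}-3-(prop-2-en-1-yloxy)benzoate | COC(=O)c1ccc(O[C@H](C=O)COCc2ccccc2)c(OCC=C)c1 | intermediate
8 | 4-bromo-2-methoxyphenol | COc1cc(Br)ccc1O | starting material
9 | 1-(benzyloxy)-4-bromo-2-methoxybenzene | COc1cc(Br)ccc1OCc1ccccc1 | intermediate
10 | [4-(benzyloxy)-3-methoxyphenyl]magnesium bromide | COc1cc([Mg]Br)ccc1OCc1ccccc1 | intermediate (not isolated)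
11 | methyl 4-{[(2S)-1-(benzyloxy)-3-[4-(benzyloxy)-3-methoxyphenyl]-3-hydroxypropan-2-yl]oxy}-3-(prop-2-en-1-yloxy)benzoate, both C3 epimers | COc1cc(C(O)[C@H](COCc2ccccc2)Oc2ccc(C(=O)OC)cc2OCC=C)ccc1OCc1ccccc1 | intermediate
12 | methyl 4-{[(2S)-1-(benzyloxy)-3-[4-(benzyloxy)-3-methoxyphenyl]-3-hydroxypropan-2-yl]oxy}-3-hydroxybenzoate, both C3 epimers | COc1cc(C(O)[C@H](COCc2ccccc2)Oc2ccc(C(=O)OC)cc2O)ccc1OCc1ccccc1 | intermediate
13 | methyl (2S,3S)-3-[4-(benzyloxy)-3-methoxyphenyl]-2-[(benzyloxy)methyl]-2,3-dihydro-1,4-benzodioxine-6-carboxylate | COc1cc([C@@H]2Oc3cc(C(=O)OC)ccc3O[C@H]2COCc2ccccc2)ccc1OCc1ccccc1 | intermediate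
14 | [(2S,3S)-3-[4-(benzyloxy)-3-methoxyphenyl]-2-[(benzyloxy)methyl]-2,3-dihydro-1,4-benzodioxin-6-yl]methanol | COc1cc([C@@H]2Oc3cc(CO)ccc3O[C@H]2COCc2ccccc2)ccc1OCc1ccccc1 | intermediate
15 | (2S,3S)-3-[4-(benzyloxy)-3-methoxyphenyl]-2-[(benzyloxy)methyl]-2,3-dihydro-1,4-benzodioxine-6-carbaldehyde | COc1cc([C@@H]2Oc3cc(C=O)ccc3O[C@H]2COCc2ccccc2)ccc1OCc1ccccc1 | intermediate
16 | 1-(2,4,6-trihydroxyphenyl)ethan-1-one | CC(=O)c1c(O)cc(O)cc1O | starting material
17 | 1-[2,4-bis(benzyloxy)-6-hydroxyphenyl]ethan-1-one | CC(=O)c1c(O)cc(OCc2ccccc2)cc1OCc1ccccc1 | intermediate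
18 | (2E)-1-[2,4-bis(benzyloxy)-6-hydroxyphenyl]-3-[(2S,3S)-3-[4-(benzyloxy)-3-methoxyphenyl]-2-[(benzyloxy)methyl]-2,3-dihydro-1,4-benzodioxin-6-yl]prop-2-en-1-one | COc1cc([C@@H]2Oc3cc(/C=C/C(=O)c4c(O)cc(OCc5ccccc5)cc4OCc4ccccc4)ccc3O[C@H]2COCc2ccccc2)ccc1OCc1ccccc1 | intermediate
19 | 5,7-bis(benzyloxy)-2-[(2S,3S)-3-[4-(benzyloxy)-3-methoxyphenyl]-2-[(benzyloxy)methyl]-2,3-dihydro-1,4-benzodioxin-6-yl]-3-hydroxy-2,3-dihydro-4H-chromen-4-one, 2,3-trans on ring C, both diastereomers | COc1cc([C@@H]2Oc3cc(C4Oc5cc(OCc6ccccc6)cc(OCc6ccccc6)c5C(=O)C4O)ccc3O[C@H]2COCc2ccccc2)ccc1OCc1ccccc1 | intermediate (not isolated)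
20 | 5,7-bis(benzyloxy)-2-[(2S,3S)-3-[4-(benzyloxy)-3-methoxyphenyl]-2-[(benzyloxy)methyl]-2,3-dihydro-1,4-benzodioxin-6-yl]-3-hydroxy-4H-chromen-4-one | COc1cc([C@@H]2Oc3cc(-c4oc5cc(OCc6ccccc6)cc(OCc6ccccc6)c5c(=O)c4O)ccc3O[C@H]2COCc2ccccc2)ccc1OCc1ccccc1 | intermediate
21 | 2,3-dehydrosilybin B, 2-[(2S,3S)-3-(4-hydroxy-3-methoxyphenyl)-2-(hydroxymethyl)-2,3-dihydro-1,4-benzodioxin-6-yl]-3,5,7-trihydroxy-4H-chromen-4-one | COc1cc([C@@H]2Oc3cc(-c4oc5cc(O)cc(O)c5c(=O)c4O)ccc3O[C@H]2CO)ccc1O | target

**Totals.** Total step count: 15. Longest linear sequence: 12 steps (3 → 4 → 5 → 6 → 7 → 11 → 12 → 13 → 14 → 15 → 18 → 20 → 21; the sequence from 1 is equally long).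

**Steps most likely to fail**

Step 9. The C11 cation may lose the C10 proton to an enol ether, the channel known from acidolysis of arylglycerol beta-aryl ethers, which would erase the C10 configuration and divert material. Equilibration may also stop before the cis isomer has drained into the trans form. The fallback closes the same bond without a cation. It sets out from 11, which is oxidised with Dess–Martin periodinane in CH2Cl2 to the aryl ketone methyl 4-{[(2S)-1-(benzyloxy)-3-[4-(benzyloxy)-3-methoxyphenyl]-3-oxopropan-2-yl]oxy}-3-(prop-2-en-1-yloxy)benzoate F1. Reduction with Zn(BH4)2 in Et2O at −20 °C, chosen for chelation between the ketone and the alpha-aryloxy oxygen, should favour the anti (2S,3R) carbinol F2; any syn epimer would be separated and returned to F1. Deallylation with Pd(PPh3)4 and morpholine gives the anti (2S,3R) phenol carbinol F3. Intramolecular Mitsunobu etherification (PPh3, DIAD, THF) then forms O3'–C11 by SN2 with inversion at C11 and comes back to the route at 13.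

Step 14. The 2'-phenoxide may close on the alpha-carbon in a five-membered mode and give an aurone, a course favoured by the 6'-benzyloxy group that twists the enone out of plane. The fallback separates ring closure from hydroxylation. It sets out from 18, which with I2 (0.1 equiv) in DMSO at 120 °C should undergo oxidative cyclisation to the flavone 5,7-bis(benzyloxy)-2-[(2S,3S)-3-[4-(benzyloxy)-3-methoxyphenyl]-2-[(benzyloxy)methyl]-2,3-dihydro-1,4-benzodioxin-6-yl]-4H-chromen-4-one F4. Dimethyldioxirane in acetone/CH2Cl2 at 0 °C should then epoxidise the ring C double bond to the flavone 2,3-epoxide F5, which opens to the flavonol on brief exposure to catalytic TsOH·H2O. The route is rejoined at 20.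

Step 7. The basic Grignard reagent may enolise the alpha-aryloxy aldehyde, which erodes the C10 configuration or expels benzyl alcohol by beta-elimination, and excess reagent may attack the ester. The fallback replaces the magnesium nucleophile by a non-basic one. It sets out from 9 by way of 10, which is transmetalated with ClTi(OiPr)3 in THF at −78 °C to the aryltitanium reagent [4-(benzyloxy)-3-methoxyphenyl]tri(propan-2-yloxy)titanium F6. This aldehyde-selective reagent is added to 7 at −40 → 0 °C and returns to the route at 11.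

**Further compounds**

F1 | step 9 | methyl 4-{[(2S)-1-(benzyloxy)-3-[4-(benzyloxy)-3-methoxyphenyl]-3-oxopropan-2-yl]oxy}-3-(prop-2-en-1-yloxy)benzoate | COc1cc(C(=O)[C@H](COCc2ccccc2)Oc2ccc(C(=O)OC)cc2OCC=C)ccc1OCc1ccccc1
F2 | step 9 | methyl 4-{[(2S,3R)-1-(benzyloxy)-3-[4-(benzyloxy)-3-methoxyphenyl]-3-hydroxypropan-2-yl]oxy}-3-(prop-2-en-1-yloxy)benzoate | COc1cc([C@@H](O)[C@H](COCc2ccccc2)Oc2ccc(C(=O)OC)cc2OCC=C)ccc1OCc1ccccc1
F3 | step 9 | methyl 4-{[(2S,3R)-1-(benzyloxy)-3-[4-(benzyloxy)-3-methoxyphenyl]-3-hydroxypropan-2-yl]oxy}-3-hydroxybenzoate | COc1cc([C@@H](O)[C@H](COCc2ccccc2)Oc2ccc(C(=O)OC)cc2O)ccc1OCc1ccccc1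
F4 | step 14 | 5,7-bis(benzyloxy)-2-[(2S,3S)-3-[4-(benzyloxy)-3-methoxyphenyl]-2-[(benzyloxy)methyl]-2,3-dihydro-1,4-benzodioxin-6-yl]-4H-chromen-4-one | COc1cc([C@@H]2Oc3cc(-c4cc(=O)c5c(OCc6ccccc6)cc(OCc6ccccc6)cc5o4)ccc3O[C@H]2COCc2ccccc2)ccc1OCc1ccccc1
F5 | step 14 | 2,3-epoxide of F4, 5,7-bis(benzyloxy)-2-aryl-2,3-epoxychroman-4-one with the same (2S,3S)-benzodioxinyl group, both epoxide diastereomers | COc1cc([C@@H]2Oc3cc(C45OC4C(=O)c4c(OCc6ccccc6)cc(OCc6ccccc6)cc4O5)ccc3O[C@H]2COCc2ccccc2)ccc1OCc1ccccc1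
F6 | step 7 | [4-(benzyloxy)-3-methoxyphenyl]tri(propan-2-yloxy)titanium | COc1cc([Ti](OC(C)C)(OC(C)C)OC(C)C)ccc1OCc1ccccc1
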